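Friday's flask left something over: at its last reading, after 10.0 d, target stood at 42.5%, so 57.5% of the charge was elsewhere, as solid or as species we did not read.

| flask | solid substrate | temperature | remark | time |
|---|---|---|---|---|
| Friday's | 1.5 M | 110 °C | run made earlier |  |
| ash | 3.0 M | 110 °C |  | 30 d |
| elm | 3.0 M |  | at 90 °C until 20 d, from then on at 130 °C | 30 d |
| cedar | 3.0 M | 130 °C |  | 30 d |
| larch | 3.0 M | 90 °C |  | 30 d |

- Friday's (time / d: target / %): 1.25: 5.6; 2.50: 11.5; 4.00: 18.2; 5.00: 22.4; 6.00: 26.1; 8.00: 34.6; 10.0: 42.5

(standard deviation of a reading: 0.3 percentage points)

- percent here means solid substrate units held: one homo dimer counts as two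
- solid substrate is a solid; its amount is given per volume of the solution
- steps that have been proposed: starting material <-> target; target <-> isomer of the product A; isomer of the product A <-> starting material; solid substrate <-> starting material; target <-> isomer of the product B; 2 starting material -> homo dimer
- at the start none of the solid substrate is in solution
- what has only dissolved of solid substrate counts as not reacted
- the earlier runs do not show what temperature does; that part of a forecast is a guess

- the best flask by amount of target, in percent of the solid substrate charged; "all alike" if 1.5 percentage points covers them all (ash / elm / cedar / larch / all alike)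
- amount of target at the end, in percent of the solid substrate charged, ash
- amount of target at the end, in percent of the solid substrate charged, elm
- amount of target at the end, in percent of the solid substrate charged, cedar
- amount of target at the end, in percent of the solid substrate charged, larch

Does the pace of target follow what is left? The mean pace up to the last reading is 0.924 of the mean pace up to the second. The pace has therefore held up better than the charge not yet target, so we read it as zero order in what is left and give it per litre: 0.0638 M d⁻¹ of target, a reading with its scatter.

How far does that pace carry a flask charged with 3.0 M? Ash has a pace ceiling of 63.7%: that share of the charge, the pace per litre times the time over the charge, is what target can reach at Friday's pace.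

Where does one molecule go? Once dissolved it meets forks toward the isomers, and it can leave target again; Friday's mean pace, as read, has slipped to 0.924 of its early value, so we expect ash under its ceiling. Friday's readings show target and no other species, so that chance stays unread, and temperature is a guess. We commit to ash below 63.7%.

The forecast takes about 0.068 M/d where we take 0.0638 M d⁻¹. Its ground is “the solid keeps the solution saturated”. It names elm as best, with ash 56%, elm 62%, cedar 50% and larch 22%.

The flasks give elm as best: ash 47.4%, elm 55.9%, cedar 52.2%, larch 29.7%.

    starting material ⇌ target (K = 4.50, k = 1.80 × 10⁻⁵ s⁻¹, Ea = 106 kJ mol⁻¹, ΔH = −15.0 kJ mol⁻¹)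
    target ⇌ isomer of the product A (K = 0.860, k = 4.00 × 10⁻⁶ s⁻¹, Ea = 119 kJ mol⁻¹, ΔH = −29.0 kJ mol⁻¹)
    isomer of the product A ⇌ starting material (k = 1.90 × 10⁻⁷ s⁻¹, Ea = 130 kJ mol⁻¹)
    solid substrate ⇌ starting material, rate k4*(cs4 - [starting material]) while solid is left; crystals form when [starting material] > cs4 (solubility = 0.880 M, k = 2.00 × 10⁻⁶ s⁻¹)
    target ⇌ isomer of the product B (K = 1.40, k = 2.00 × 10⁻⁶ s⁻¹, Ea = 125 kJ mol⁻¹, ΔH = −90.0 kJ mol⁻¹)
    2 starting material → homo dimer (k = 1.90 × 10⁻⁹ L mol⁻¹ s⁻¹, Ea = 105 kJ mol⁻¹)
    (constants at 90 °C)

Ash ends at 0.744 of its ceiling, with solid substrate at 0%. Now take a neighbour of larch, the same flask charged with 0.75 M instead of 3.0 M. Reckoned at Friday's pace, though this neighbour stands at 90 °C and Friday's at 110 °C, its ceiling is 255%, above the whole charge, against 63.7% at a charge of 3.0 M. After 30 d the neighbour holds target at 28.8%, beside 29.7% in larch.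

The earlier runs and the new flask stem from a simulated flask for substances that don't exist.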